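An excess of 95% means a ratio [left-handed substrate]/[right-handed substrate] of 0.0256, and the flask has until 10 h to reach it.

| setting | elm | cedar | ash | flask |
|---|---|---|---|---|
| left-handed substrate | 0.30 M | 0.30 M | 0.30 M | 0.30 M |
| right-handed substrate | 0.30 M | 0.30 M | 0.30 M | 0.30 M |
| partner | 0.60 M | 0.60 M | 0.30 M | 0.600 M |
| free catalyst | 20 mM | 45 mM | 30 mM | 30 mM |
| remark | run made earlier | run made earlier | run made earlier |  |
| time |  |  |  | 10 h |

| run | time / h | right-handed substrate / % | left-handed substrate / % | left-handed product / % |
|---|---|---|---|---|
| elm | 0.417 | 45 | 46 | 7 |
| elm | 1.33 | 49 | 40 | 9 |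
| elm | 2.00 | 50 | 35 | 16 |
| elm | 3.00 | 49 | 30 | 20 |
| elm | 5.00 | 49 | 27 | 21 |
| elm | 6.00 | 52 | 26 | 26 |
| cedar | 0.417 | 47 | 41 | 7 |
| cedar | 1.33 | 50 | 32 | 16 |
| cedar | 2.00 | 46 | 27 | 25 |
| cedar | 3.00 | 51 | 22 | 28 |
| cedar | 5.00 | 49 | 21 | 30 |
| cedar | 6.00 | 50 | 20 | 32 |
| ash | 1.33 | 51 | 41 | 9 |
| ash | 2.50 | 50 | 38 | 10 |
| ash | 4.00 | 51 | 35 | 14 |
| ash | 5.00 | 49 | 37 | 13 |
| ash | 6.00 | 50 | 32 | 16 |

(each reading ± 1.5 percentage points)

- whether the excess of right-handed substrate over left-handed substrate among what is left of the two reaches 95% by 10 h (no / yes)
- the highest excess of right-handed substrate over left-handed substrate among what is left of the two up to 10 h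

- free catalyst is single-handed; left-handed substrate and right-handed substrate are mirror images of each other, charged as a racemate, each of them at the stated concentration
- the analysis behind the earlier runs scatters by 1.5 percentage points, standard deviation
- steps under discussion: partner + free catalyst + left-handed substrate -> free catalyst + left-handed product; partner + free catalyst + right-handed substrate -> free catalyst + right-handed product; free catalyst <-> dormant form; 2 free catalyst <-> resting dimer; 2 free catalyst -> spent catalyst

In the flask, left-handed substrate is the limiting reagent against partner, at 0.30 M against 0.600 M. Each turnover of left-handed substrate takes one of each, so [partner] − [left-handed substrate] keeps its charged value as long as right-handed substrate does not react. If the main step is first order in each, the balance of left-handed substrate integrates to a catalyst dose G, the rate constant times the time integral of [free catalyst]: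

G = ln( ([partner]/[partner] charged) / ([left-handed substrate]/[left-handed substrate] charged) ) / ([partner] charged − [left-handed substrate] charged)

Right-handed substrate holds at 50% at cedar's last reading, so the target ratio asks for:

G needed = 9.99 /M

The reckoning here builds the flask up in stages.

Main step alone, catalyst intact: cedar's first reading, scaled to the flask's catalyst and time, gives

G = 5.55 /M

This leaves [left-handed substrate] at 31.3 mM, an excess of 81.1%, and the dose is already less than needed.

Adding catalyst loss in pairs: G should then follow catalyst charge × time. Elm at 360 M·s and cedar at 324 M·s do read alike, 27% and 27% of left-handed substrate. The flask's product is 1080 M·s, close to cedar's last 972 M·s, and that reading gives 1.87 /M of catalyst dose. The excess read there is 42.9%.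

Adding the rest: the dormant form and resting dimer are not read apart in these runs, and this reckoning leaves what they do inside cedar's reading. The flask's product is larger than cedar's, so the number moves up slightly, and the dose needed is 5.34 times cedar's.

This reckoning commits to no, at just above that excess. The forecast says no and 45%, a little higher: “All runs stall, and the stall comes sooner at higher catalyst loading.”

The flask gives no and 45.0%.

    partner + free catalyst + left-handed substrate → free catalyst + left-handed product (k = 30.2 /M²/h)
    partner + free catalyst + right-handed substrate → free catalyst + right-handed product (k = 0.253 /M²/h)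
    free catalyst ⇌ dormant form (K = 0.903, k = 0.101 /h)
    2 free catalyst ⇌ resting dimer (K = 10.6 /M, k = 94.4 /M/h)
    2 free catalyst → spent catalyst (k = 18.5 /M/h)

At 10.0 h the flask keeps 38% of its left-handed substrate and 68% of its partner, a dose of 2.00 /M. The answer changes in the neighbouring flask with 2.4 M of partner, where free catalyst stands at 9.58%, as in the flask (9.58%). Carrying cedar's 1.87 /M there, with the larger charged difference, gives [left-handed substrate] of 5.24 mM, or 1.75% of its charge. The neighbour keeps 1.3%, and its excess reaches 97.4%.

The runs are calculated for substances that don't exist, and the scatter is random.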